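The route rests on a hidden symmetry. The quaternary ring carbon C1 of the cyclohexane bears two identical two-carbon arms: C6–C5 inside the ring, and the CH2–CH2 tether to the chromene. Both arms are traced back to vinyl groups. C1 then becomes a prochiral divinyl carbon in an open-chain triene ketone that carries only the C3 methyl stereocentre. One catalyst-controlled, group-selective ring-closing metathesis joins C5 to C6, closes the carbocycle, fixes quaternary C1 and leaves the other vinyl group as the handle for the tether. B-alkyl Suzuki coupling, asymmetric O-allylation of a symmetric dihydroxybenzaldehyde, double methylenation and a second metathesis complete the chromene.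

Key step: step 4

Assumption: the antipode of the chiral molybdenum aryloxide (step 4) and of the Trost ligand (step 11) that gives the drawn configuration is fixed by a trial run; both antipodes of each are available and nothing else in the route changes.

Step 1
Reactants: 1 (S)-4-benzyl-3-propanoyl-1,3-oxazolidin-2-one; 2 allyl iodide
Product: 3 (S)-4-benzyl-3-[(2R)-2-methylpent-4-enoyl]-1,3-oxazolidin-2-one
Conditions: NaHMDS, THF, −78 °C; then 2, −78 → −45 °C
Reagents that add atoms: none
Why: Evans asymmetric alkylation: the benzyl group shields one face of the chelated sodium Z-enolate, so allyl iodide enters from the other face and sets the (R)-configured methyl-bearing carbon that becomes ring C3.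

Step 2
Reactants: 3
Product: 4 (2R)-N-methoxy-N,2-dimethylpent-4-enamide
Conditions: MeONHMe·HCl, AlMe3, CH2Cl2, −10 °C → rt
Reagents that add atoms: N,O-dimethylhydroxylamine hydrochloride, CNOC.Cl
Why: Weinreb aminolysis of the imide: the aluminium amide attacks the exocyclic carbonyl of this unhindered α-methyl acyl group, frees the auxiliary and leaves the α-stereocentre untouched.

Step 3
Reactants: 4; 5 3-methylpenta-1,4-diene
Product: 8 (5R)-3-ethenyl-3,5-dimethylocta-1,7-dien-4-one, via 3-methylpentadienyllithium 6 (not isolated), via 3-methylpentadienylmagnesium bromide 7 (not isolated)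
Conditions: 5, s-BuLi, THF, −78 → 0 °C; MgBr2·OEt2, −78 °C; 4, −78 → 0 °C; aq NH4Cl
Reagents that add atoms: none
Why: Weinreb ketone synthesis with an allylic Grignard reagent: the σ-bound pentadienylmagnesium reacts through a six-membered SE2' transition state at its methyl-bearing γ-carbon and creates the divinyl quaternary carbon, the chelated tetrahedral intermediate stops over-addition and protects the α-stereocentre until the quench, and no new stereocentre arises because the two vinyl groups are identical.

Step 4
Reactants: 8
Product: 9 (2S,6R)-2-ethenyl-2,6-dimethylcyclohex-3-en-1-one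
Conditions: Mo(N-2,6-iPr2C6H3)(CHCMe2Ph)(2,5-dimethylpyrrolide)(OAr*) (5 mol %, made in situ from the bis-pyrrolide and enantiopure 3,3'-dibromo-2'-(TBSO)-octahydrobinaphthol), C6H6, 22 °C, vented under N2
Reagents that add atoms: none
Why: The chiral molybdenum alkylidene first exchanges with the unhindered allyl terminus (future ring C5), then undergoes an intramolecular [2+2] with one of the two vinyl groups on the prochiral carbon and cycloreverts, which releases ethylene and gives the C5=C6 ring alkene. The closest known reaction type is the desymmetrising asymmetric ring-closing metathesis of trienes with a divinyl-substituted all-carbon quaternary centre by stereogenic-at-molybdenum monoaryloxide pyrrolide catalysts, run here as a selection between diastereotopic groups. One ring is closed, the six-membered carbocycle, by metathesis of a 1,7-diene, and ring size is unambiguous because vinyl–vinyl closure would give a cyclopropene. The one new stereocentre, quaternary C1 of the target (C2 of 9), is controlled by the catalyst, whose bulky aryloxide and small imido ligand admit the metallacyclobutane with only one of the two vinyl groups, while the resident methyl centre sits pseudo-equatorial and acts at most as a matched or mismatched modifier. The step needs three selectivities: site-selective initiation (secured by the steric gap between the allyl CH=CH2 and the two neopentyl-type vinyl groups), group selectivity (secured by the catalyst) and tolerance of the carbonyl (secured by a ketone flanked by a quaternary and a tertiary carbon, a class that molybdenum alkylidenes leave intact). The medium is neutral, so the α-stereocentre is not epimerised, and loss of ethylene makes the closure irreversible.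

Step 5
Reactants: 10 but-2-yn-1-ol
Product: 12 (Z)-3-iodobut-2-en-1-ol, via cyclic sodium alkenylalanate 11 (not isolated)
Conditions: Red-Al, THF, 0 °C → rt; I2, THF, −78 °C
Reagents that add atoms: iodine, II
Why: Hydroxyl-directed trans-hydroalumination of the propargylic alcohol places aluminium on C3 in a five-membered alanate, and iodinolysis with retention gives only the Z-iodide.

Step 6
Reactants: 9; 12
Product: 14 (2S,6R)-2-[(3Z)-5-hydroxy-3-methylpent-3-en-1-yl]-2,6-dimethylcyclohex-3-en-1-one, via B-alkyl-9-BBN adduct 13 (not isolated)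
Conditions: 9-BBN (1.1 equiv), THF, 0 °C → rt; then 12, PdCl2(dppf), AsPh3, Cs2CO3, DMF–H2O, rt
Reagents that add atoms: none
Why: Hydroboration/B-alkyl Suzuki–Miyaura coupling: 9-BBN adds to the monosubstituted vinyl group much faster than to the cis ring alkene or the doubly flanked ketone, and the sp3–sp2 coupling keeps the Z geometry and does not touch the stereocentres.

Step 7
Reactants: 14
Product: 15 (2R,6R)-2-[(3Z)-5-hydroxy-3-methylpent-3-en-1-yl]-2,6-dimethylcyclohexan-1-one
Conditions: H2 (1 atm), RhCl(PPh3)3, benzene, rt
Reagents that add atoms: none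
Why: Homogeneous hydrogenation with Wilkinson's catalyst discriminates by degree of substitution, so the cis-disubstituted ring alkene is saturated and the trisubstituted alkene stays, which turns the metathesis bond into the C5–C6 single bond.

Step 8
Reactants: 15
Product: 16 (2Z)-5-[(1R,3R)-1,3-dimethyl-2-oxocyclohexyl]-3-methylpent-2-en-1-yl methyl carbonate
Conditions: ClCO2Me, pyridine, CH2Cl2, 0 °C
Reagents that add atoms: methyl chloroformate, COC(=O)Cl
Why: Acylation of the primary allylic alcohol with a chloroformate gives the ionisable carbonate needed for π-allyl chemistry.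

Step 9
Reactants: 17 3,4,5-trimethoxybenzaldehyde
Product: 18 2,6-dibromo-3,4,5-trimethoxybenzaldehyde
Conditions: Br2 (2.4 equiv), AcOH, rt → 60 °C
Reagents that add atoms: bromine, BrBr
Why: Twofold electrophilic aromatic bromination: the only two free ring positions are each ortho and para to methoxy groups, so the symmetric dibromide is the only possible dibromide.

Step 10
Reactants: 18
Product: 19 2,6-dihydroxy-3,4,5-trimethoxybenzaldehyde
Conditions: Cu(acac)2, BHMPO oxalamide ligand, LiOH·H2O, DMSO–H2O, 80 °C; aq HCl
Reagents that add atoms: lithium hydroxide, [Li+].[OH-]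
Why: Copper-catalysed Ullmann-type hydroxylation of aryl bromides, assisted by the ortho-formyl group, exchanges both bromines for hydroxyl groups and gives the symmetric phenol.

Step 11
Reactants: 16; 19 (1.5 equiv)
Product: 20 2-{[(3S)-5-[(1R,3R)-1,3-dimethyl-2-oxocyclohexyl]-3-methylpent-1-en-3-yl]oxy}-6-hydroxy-3,4,5-trimethoxybenzaldehyde
Conditions: Pd2(dba)3·CHCl3, (R,R)-DACH-phenyl Trost ligand (see assumption), CH2Cl2, 0 °C → rt
Reagents that add atoms: none
Why: Trost asymmetric allylic alkylation of a phenol: ionisation gives a 1,1-disubstituted π-allylpalladium complex whose faces equilibrate by π–σ–π at the CH2 terminus, the phenoxide attacks the more substituted terminus inside the chiral pocket and sets the (S)-configured tertiary ether carbon (chromene C2), and only one mono-ether can form because 19 has two equivalent hydroxyl groups and no free ring carbon.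

Step 12
Reactants: 20
Product: 21 2-ethenyl-3-{[(3S)-5-[(1R,3R)-1,3-dimethyl-2-methylidenecyclohexyl]-3-methylpent-1-en-3-yl]oxy}-4,5,6-trimethoxyphenol
Conditions: Tebbe reagent (4 equiv), pyridine, THF–toluene, −40 °C → rt; aq NaOH
Reagents that add atoms: Tebbe reagent, C[Al](C)[CH2-].[Cl-].[Ti+4].c1cc[cH-]c1.c1cc[cH-]c1
Why: Tebbe methylenation converts the aldehyde and the hindered, enolisable ketone in one operation, and because the titanium carbene is small and non-basic the α-stereocentre (ring C3) is not epimerised while the exocyclic methylene and the styrene are installed together.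

Step 13
Reactants: 21
Product: 22 (2S)-2-{2-[(1R,3R)-1,3-dimethyl-2-methylidenecyclohexyl]ethyl}-6,7,8-trimethoxy-2-methyl-2H-chromen-5-ol
Conditions: Grubbs II (5 mol %), CH2Cl2, 40 °C
Reagents that add atoms: none
Why: Ring-closing metathesis of the 2-vinylaryl 1,1-disubstituted allyl ether closes the 2H-pyran ring without touching the C2–O bond, and the exocyclic methylene, flanked by a quaternary and a tertiary carbon, is too hindered to take part.

Compound list
1 | (S)-4-benzyl-3-propanoyl-1,3-oxazolidin-2-one | O=C1OC[C@H](Cc2ccccc2)N1C(=O)CC | starting material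
2 | allyl iodide | C=CCI | starting material
3 | (S)-4-benzyl-3-[(2R)-2-methylpent-4-enoyl]-1,3-oxazolidin-2-one | O=C1OC[C@H](Cc2ccccc2)N1C(=O)[C@H](C)CC=C | intermediate
4 | (2R)-N-methoxy-N,2-dimethylpent-4-enamide | CON(C)C(=O)[C@H](C)CC=C | intermediate
5 | 3-methylpenta-1,4-diene | C=CC(C)C=C | starting material
6 | 3-methylpentadienyllithium | [Li]CC=C(C)C=C | intermediate
7 | 3-methylpentadienylmagnesium bromide | Br[Mg]CC=C(C)C=C | intermediate
8 | (5R)-3-ethenyl-3,5-dimethylocta-1,7-dien-4-one | O=C([C@H](C)CC=C)C(C)(C=C)C=C | intermediate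
9 | (2S,6R)-2-ethenyl-2,6-dimethylcyclohex-3-en-1-one | O=C1[C@H](C)CC=C[C@]1(C)C=C | intermediate
10 | but-2-yn-1-ol | CC#CCO | starting material
11 | cyclic sodium alkenylalanate (five-membered O–Al–C ring, two 2-methoxyethoxy ligands) | CC1=CCO[Al-]1(OCCOC)OCCOC.[Na+] | intermediate
12 | (Z)-3-iodobut-2-en-1-ol | C/C(I)=C/CO | intermediate
13 | 9-{2-[(1S,5R)-1,5-dimethyl-6-oxocyclohex-2-en-1-yl]ethyl}-9-borabicyclo[3.3.1]nonane | O=C1[C@H](C)CC=C[C@]1(C)CCB1C2CCCC1CCC2 | intermediate
14 | (2S,6R)-2-[(3Z)-5-hydroxy-3-methylpent-3-en-1-yl]-2,6-dimethylcyclohex-3-en-1-one | O=C1[C@H](C)CC=C[C@]1(C)CC/C(C)=C\CO | intermediate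
15 | (2R,6R)-2-[(3Z)-5-hydroxy-3-methylpent-3-en-1-yl]-2,6-dimethylcyclohexan-1-one | O=C1[C@H](C)CCC[C@]1(C)CC/C(C)=C\CO | intermediate
16 | (2Z)-5-[(1R,3R)-1,3-dimethyl-2-oxocyclohexyl]-3-methylpent-2-en-1-yl methyl carbonate | O=C1[C@H](C)CCC[C@]1(C)CC/C(C)=C\COC(=O)OC | intermediate
17 | 3,4,5-trimethoxybenzaldehyde | COc1cc(C=O)cc(OC)c1OC | starting material
18 | 2,6-dibromo-3,4,5-trimethoxybenzaldehyde | COc1c(Br)c(C=O)c(Br)c(OC)c1OC | intermediate
19 | 2,6-dihydroxy-3,4,5-trimethoxybenzaldehyde | COc1c(O)c(C=O)c(O)c(OC)c1OC | intermediate
20 | 2-{[(3S)-5-[(1R,3R)-1,3-dimethyl-2-oxocyclohexyl]-3-methylpent-1-en-3-yl]oxy}-6-hydroxy-3,4,5-trimethoxybenzaldehyde | O=C1[C@H](C)CCC[C@]1(C)CC[C@@](Oc2c(OC)c(OC)c(OC)c(O)c2C=O)(C)C=C | intermediate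
21 | 2-ethenyl-3-{[(3S)-5-[(1R,3R)-1,3-dimethyl-2-methylidenecyclohexyl]-3-methylpent-1-en-3-yl]oxy}-4,5,6-trimethoxyphenol | C=C1[C@H](C)CCC[C@]1(C)CC[C@@](Oc2c(OC)c(OC)c(OC)c(O)c2C=C)(C)C=C | intermediate
22 | (2S)-2-{2-[(1R,3R)-1,3-dimethyl-2-methylidenecyclohexyl]ethyl}-6,7,8-trimethoxy-2-methyl-2H-chromen-5-ol | C=C1[C@H](C)CCC[C@]1(C)CC[C@@]1(C)C=Cc2c(O)c(OC)c(OC)c(OC)c2O1 | target

Total step count: 13. Longest linear sequence: 10 steps (1–4, 6–8, 11–13).

Steps most likely to fail

Step 4. The chiral alkylidene may discriminate too weakly between the two diastereotopic vinyl groups if its preference is mismatched with the resident methyl centre. Turnover may also stall on the crowded neopentyl-type alkenes.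
- In the fallback the quaternary centre is set before ring closure by a catalyst-controlled carbonyl allylation, and the same ring bond is then closed with an achiral ruthenium catalyst. It sets out from 3.
- LiBH4 (Et2O, H2O, 0 °C) gives (R)-2-methylpent-4-en-1-ol F1.
- Iridium-catalysed transfer-hydrogenative tert-(hydroxy)prenylation of F1 with isoprene oxide (cyclometallated π-allyliridium C,O-benzoate of one Tol-BINAP antipode, K3PO4, THF, 60 °C) is anti-selective, catalyst-controlled and known to build all-carbon quaternary centres. It gives (2R,3R,4R)-2-ethenyl-2,4-dimethylhept-6-ene-1,3-diol F2.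
- Grubbs II closes this 1,7-diene to (1R,2R,6R)-2-(hydroxymethyl)-2,6-dimethylcyclohex-3-en-1-ol F3.
- TEMPO/PhI(OAc)2 oxidises only the primary alcohol to 6-hydroxy-1,5-dimethylcyclohex-2-ene-1-carbaldehyde F4.
- Ph3P=CH2 converts F4 into 2-ethenyl-2,6-dimethylcyclohex-3-en-1-ol F5, and Dess–Martin oxidation comes back to the route at 9.

Step 11. The hindered, di-ortho-substituted phenoxide may attack the unsubstituted allyl terminus. The π-allyl complex may lose a β-hydrogen to give a diene. The acidic phenol may also leave again from the product, which erodes the configuration.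
- In the fallback the stereocentre is moved to a reagent-controlled epoxidation and is then transferred stereospecifically. It sets out from 15.
- Sharpless epoxidation with D-(−)-diethyl tartrate (Ti(OiPr)4, TBHP, 4 Å sieves, −20 °C) gives [(2R,3S)-3-{2-[(1R,3R)-1,3-dimethyl-2-oxocyclohexyl]ethyl}-3-methyloxiran-2-yl]methanol F6, whose tertiary C–O bond already has the final configuration.
- I2, PPh3 and imidazole give the corresponding epoxy iodide F7.
- Zinc in ethanol opens F7 reductively to (2R,6R)-2-[(3S)-3-hydroxy-3-methylpent-4-en-1-yl]-2,6-dimethylcyclohexan-1-one F8.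
- ClCO2Me with DMAP and pyridine gives the tertiary methyl carbonate F9.
- Rhodium-catalysed allylic etherification (RhCl(PPh3)3, P(OMe)3, THF) with the sodium phenoxide of 19 is regioretentive and proceeds with net retention. It comes back to the route at 20.

Step 3. The pentadienyl reagent may react through a terminal carbon instead of the central one. Addition to the amide may stall for steric reasons, or the reagent may simply deprotonate the amide.
- In the fallback the acylation is replaced by addition to the far more electrophilic aldehyde followed by oxidation. It sets out from 4.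
- DIBAL-H (THF, −78 °C) gives (R)-2-methylpent-4-enal F10.
- The anion 6 is transmetallated with ZnBr2 to 3-methylpentadienylzinc bromide F11, which adds through the same γ-selective cyclic transition state. This gives (5R)-3-ethenyl-3,5-dimethylocta-1,7-dien-4-ol F12 as both carbinol epimers.
- Dess–Martin oxidation removes that centre and comes back to the route at 8.

Further compounds
F1 | step 4 | (R)-2-methylpent-4-en-1-ol | OC[C@H](C)CC=C
F2 | step 4 | (2R,3R,4R)-2-ethenyl-2,4-dimethylhept-6-ene-1,3-diol | O[C@H]([C@H](C)CC=C)[C@@](C)(CO)C=C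
F3 | step 4 | (1R,2R,6R)-2-(hydroxymethyl)-2,6-dimethylcyclohex-3-en-1-ol | O[C@@H]1[C@H](C)CC=C[C@]1(C)CO
F4 | step 4 | 6-hydroxy-1,5-dimethylcyclohex-2-ene-1-carbaldehyde | O[C@@H]1[C@H](C)CC=C[C@]1(C)C=O
F5 | step 4 | 2-ethenyl-2,6-dimethylcyclohex-3-en-1-ol | O[C@@H]1[C@H](C)CC=C[C@]1(C)C=C
F6 | step 11 | [(2R,3S)-3-{2-[(1R,3R)-1,3-dimethyl-2-oxocyclohexyl]ethyl}-3-methyloxiran-2-yl]methanol | O=C1[C@H](C)CCC[C@]1(C)CC[C@]2(C)O[C@@H]2CO
F7 | step 11 | epoxy iodide of F6 | O=C1[C@H](C)CCC[C@]1(C)CC[C@]2(C)O[C@@H]2CI
F8 | step 11 | (2R,6R)-2-[(3S)-3-hydroxy-3-methylpent-4-en-1-yl]-2,6-dimethylcyclohexan-1-one | O=C1[C@H](C)CCC[C@]1(C)CC[C@@](O)(C)C=C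
F9 | step 11 | tertiary methyl carbonate of F8 | O=C1[C@H](C)CCC[C@]1(C)CC[C@@](OC(=O)OC)(C)C=C
F10 | step 3 | (R)-2-methylpent-4-enal | O=C[C@H](C)CC=C
F11 | step 3 | 3-methylpentadienylzinc bromide | Br[Zn]CC=C(C)C=C
F12 | step 3 | (5R)-3-ethenyl-3,5-dimethylocta-1,7-dien-4-ol (both carbinol epimers) | OC([C@H](C)CC=C)C(C)(C=C)C=C
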